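## Retrosynthetic overview

1. The only ring, the 1,2-dioxan-3-ol, is formed last: γ-hydroperoxy ketone 18 closes spontaneously to the peroxyhemiketal 19. The hydroperoxide comes from Co/O2/Et3SiH hydroperoxysilylation of the 1,1-disubstituted alkene in γ,δ-unsaturated ketone 16.
2. Key C–C bond (ring C5–C6): Pd-catalysed coupling of zinc homoenolate 13, made from the chiral β-bromo ester 12 (brings the ring C4 stereocentre), with enol triflate 11. The ester is then converted to the methyl ketone.
3. Enol triflate 11 comes from methyl ketone 9, which comes from Cu/JosiPhos conjugate addition of MeMgBr to enone 8 (sets the side-chain stereocentre).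
4. Enone 8 comes from ester 5 by one-pot DIBAL reduction/Wittig; ester 5 comes from a Z-selective Wittig reaction of benzaldehyde with the ylide of ethyl 8-bromooctanoate.

Assumption: target ring atoms are numbered O1–O2–C3(OH)–C4–C5–C6; metal alkoxides/enolates that are only protonated on aqueous work-up are not numbered, whereas species generated and then consumed by a further added reagent are.

## Route

Step 1
Reactants: 1 ethyl 8-bromooctanoate
Product: 2 (8-ethoxy-8-oxooctyl)triphenylphosphonium bromide
Conditions: PPh3 (1.05 equiv), MeCN, reflux, 36 h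
Reagents that add atoms: triphenylphosphine, c1ccc(cc1)P(c1ccccc1)c1ccccc1
Why: SN2 quaternisation of triphenylphosphine by the primary bromide (phosphonium salt formation) leaves the ester untouched and creates no stereocentre.

Step 2
Reactants: 2 (8-ethoxy-8-oxooctyl)triphenylphosphonium bromide; 3 benzaldehyde
Product: 5 ethyl (8Z)-9-phenylnon-8-enoate, via phosphonium ylide 4 (not isolated)
Conditions: NaHMDS (1.0 equiv), THF, −78 °C, 30 min; then 3, −78 °C → rt
Reagents that add atoms: none
Why: Salt-free Wittig olefination of an unstabilised ylide with an aromatic aldehyde is kinetically Z-selective (expected Z:E ≥ 9:1, minor E-isomer removed on AgNO3-silica), and the phosphonium α-CH is far more acidic than the ester α-CH, so one equivalent of base gives only the ylide.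

Step 3
Reactants: 5 ethyl (8Z)-9-phenylnon-8-enoate; 6 1-(triphenyl-λ5-phosphanylidene)propan-2-one
Product: 8 (3E,11Z)-12-phenyldodeca-3,11-dien-2-one, via (8Z)-9-phenylnon-8-enal 7 (not isolated)
Conditions: DIBAL-H (1.05 equiv), CH2Cl2, −78 °C, 1 h; then 6 (1.5 equiv), −78 °C → rt, 16 h; Rochelle-salt work-up
Reagents that add atoms: none
Why: DIBAL-H half-reduction of the ethyl ester at −78 °C stops at the aluminium hemiacetal, which releases aldehyde 7 on warming in the presence of the stabilised ylide, so over-reduction is avoided and the Wittig olefination gives the (E)-enone while the Z-styrene is inert.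

Step 4
Reactants: 8 (3E,11Z)-12-phenyldodeca-3,11-dien-2-one
Product: 9 (4R,11Z)-4-methyl-12-phenyldodec-11-en-2-one
Conditions: MeMgBr (1.2 equiv), CuBr·SMe2 (5 mol %), JosiPhos (6 mol %; the antipode that gives 4R, both are commercial), t-BuOMe, −75 °C; aq NH4Cl
Reagents that add atoms: methylmagnesium bromide, C[Mg]Br
Why: Cu(I)/JosiPhos-catalysed asymmetric conjugate addition of a Grignard reagent to a linear (E)-enone (Feringa-type ACA) sets the side-chain methyl stereocentre by catalyst control, the ligand antipode being the one that delivers methyl to the enone face giving 4R (typically ≥ 95% ee for this substrate class).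

Step 5
Reactants: 9 (4R,11Z)-4-methyl-12-phenyldodec-11-en-2-one
Product: 11 (4R,11Z)-4-methyl-12-phenyldodeca-1,11-dien-2-yl trifluoromethanesulfonate, via lithium enolate 10 (not isolated)
Conditions: LDA (1.1 equiv), THF, −78 °C, 30 min; then PhNTf2 (1.15 equiv), −78 → 0 °C
Reagents that add atoms: N-phenylbis(trifluoromethanesulfonimide), O=S(=O)(N(c1ccccc1)S(=O)(=O)C(F)(F)F)C(F)(F)F; lithium diisopropylamide, [Li]N(C(C)C)C(C)C (lithium only in intermediate 10)
Why: Kinetic deprotonation of the methyl ketone by LDA at −78 °C occurs at the unhindered CH3 and not at the β-branched CH2, and O-sulfonylation of the enolate by PhNTf2 (enol triflate formation) gives the 1-alken-2-yl triflate without touching the stereocentre.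

Step 6
Reactants: 11 (4R,11Z)-4-methyl-12-phenyldodeca-1,11-dien-2-yl trifluoromethanesulfonate; 12 methyl (2S)-3-bromo-2-methylpropanoate
Product: 14 methyl (2R,6R,13Z)-2,6-dimethyl-4-methylidene-14-phenyltetradec-13-enoate, via zinc homoenolate 13 (not isolated)
Conditions: 12 (1.5 equiv), Zn dust (2.2 equiv), I2 (5 mol %), DMA, 70 °C, 3 h; then 11, PdCl2(dppf) (5 mol %), THF–DMA, 45 °C
Reagents that add atoms: zinc, [Zn] (only in intermediate 13)
Why: Negishi cross-coupling of a zinc homoenolate (β-zincio ester from zinc insertion into the C–Br bond) with an alkenyl triflate joins the ester β-carbon to the former carbonyl carbon of 9; the α-methyl stereocentre of 12 is a spectator (the organozinc does not enolise), so (S)-12 gives the (2R)-ester, and dppf favours reductive elimination over β-hydride elimination.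

Step 7
Reactants: 14 methyl (2R,6R,13Z)-2,6-dimethyl-4-methylidene-14-phenyltetradec-13-enoate
Product: 16 (3R,7R,14Z)-3,7-dimethyl-5-methylidene-15-phenylpentadec-14-en-2-one, via Weinreb amide 15 (not isolated)
Conditions: MeNH(OMe)·HCl (1.6 equiv), i-PrMgCl (3.2 equiv), THF, −20 °C, 1 h; then MeMgBr (3 equiv), −20 → 0 °C; aq NH4Cl
Reagents that add atoms: methylmagnesium bromide, C[Mg]Br; N,O-dimethylhydroxylamine hydrochloride, CNOC.Cl (N-methoxy-N-methylamino group only in intermediate 15)
Why: Aminolysis of the ester by the magnesium amide of N,O-dimethylhydroxylamine gives Weinreb amide 15, and methyl Grignard addition stops at the chelated tetrahedral adduct so only the methyl ketone is released on work-up (Weinreb ketone synthesis), without epimerising the α-stereocentre at low temperature.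

Step 8
Reactants: 16 (3R,7R,14Z)-3,7-dimethyl-5-methylidene-15-phenylpentadec-14-en-2-one
Product: 19 (3S,4R,6S)-3,4,6-trimethyl-6-[(2R,9Z)-2-methyl-10-phenyldec-9-en-1-yl]-1,2-dioxan-3-ol (target), via triethylsilyl peroxide 17 (not isolated), via hydroperoxy ketone 18 (not isolated)
Conditions: Co(thd)2 (10 mol %), O2 (1 atm), Et3SiH (2 equiv), DCE, rt; then HF·pyridine, THF, 0 °C; chromatography (silica, then HPLC) to remove the 6-epimer
Reagents that add atoms: dioxygen, O=O; triethylsilane, CC[SiH](CC)CC (silyl group only in intermediate 17)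
Why: Mukaiyama–Isayama hydroperoxysilylation (Co–H hydrogen-atom transfer to the more reactive 1,1-disubstituted alkene, O2 capture of the tertiary radical, silylation) followed by fluoride desilylation gives γ-hydroperoxy ketone 18, which closes to the six-membered peroxyhemiketal; C3 is set under thermodynamic control (axial anomeric OH, equatorial 3- and 4-methyl), C4 is retained, and C6 arises without facial control (about 1:1, so at most about half the material), the (6S) isomer being separated from its 6-epimer by chromatography.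

## Compound list

1 | ethyl 8-bromooctanoate | CCOC(=O)CCCCCCCBr | starting material
2 | (8-ethoxy-8-oxooctyl)triphenylphosphonium bromide | CCOC(=O)CCCCCCC[P+](c1ccccc1)(c1ccccc1)c1ccccc1.[Br-] | intermediate
3 | benzaldehyde | O=Cc1ccccc1 | starting material
4 | ethyl 8-(triphenyl-λ5-phosphanylidene)octanoate (phosphonium ylide) | CCOC(=O)CCCCCCC=P(c1ccccc1)(c1ccccc1)c1ccccc1 | intermediate (not isolated)
5 | ethyl (8Z)-9-phenylnon-8-enoate | CCOC(=O)CCCCCC/C=C\c1ccccc1 | intermediate
6 | 1-(triphenyl-λ5-phosphanylidene)propan-2-one | CC(=O)C=P(c1ccccc1)(c1ccccc1)c1ccccc1 | starting material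
7 | (8Z)-9-phenylnon-8-enal | O=CCCCCCC/C=C\c1ccccc1 | intermediate (not isolated)
8 | (3E,11Z)-12-phenyldodeca-3,11-dien-2-one | CC(=O)/C=C/CCCCCC/C=C\c1ccccc1 | intermediate
9 | (4R,11Z)-4-methyl-12-phenyldodec-11-en-2-one | CC(=O)C[C@H](C)CCCCCC/C=C\c1ccccc1 | intermediate
10 | lithium (4R,11Z)-4-methyl-12-phenyldodeca-1,11-dien-2-olate (lithium enolate) | [Li+].[O-]C(=C)C[C@H](C)CCCCCC/C=C\c1ccccc1 | intermediate (not isolated)
11 | (4R,11Z)-4-methyl-12-phenyldodeca-1,11-dien-2-yl trifluoromethanesulfonate | C=C(OS(=O)(=O)C(F)(F)F)C[C@H](C)CCCCCC/C=C\c1ccccc1 | intermediate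
12 | methyl (2S)-3-bromo-2-methylpropanoate | COC(=O)[C@H](C)CBr | starting material
13 | bromo[(2S)-3-methoxy-2-methyl-3-oxopropyl]zinc (zinc homoenolate) | COC(=O)[C@H](C)C[Zn]Br | intermediate (not isolated)
14 | methyl (2R,6R,13Z)-2,6-dimethyl-4-methylidene-14-phenyltetradec-13-enoate | COC(=O)[C@H](C)CC(=C)C[C@H](C)CCCCCC/C=C\c1ccccc1 | intermediate
15 | (2R,6R,13Z)-N-methoxy-N,2,6-trimethyl-4-methylidene-14-phenyltetradec-13-enamide (Weinreb amide) | CON(C)C(=O)[C@H](C)CC(=C)C[C@H](C)CCCCCC/C=C\c1ccccc1 | intermediate (not isolated)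
16 | (3R,7R,14Z)-3,7-dimethyl-5-methylidene-15-phenylpentadec-14-en-2-one | CC(=O)[C@H](C)CC(=C)C[C@H](C)CCCCCC/C=C\c1ccccc1 | intermediate
17 | (3R,5S,7R,14Z)-3,5,7-trimethyl-15-phenyl-5-[(triethylsilyl)peroxy]pentadec-14-en-2-one (formed together with its 5-epimer) | CC(=O)[C@H](C)C[C@@](C)(OO[Si](CC)(CC)CC)C[C@H](C)CCCCCC/C=C\c1ccccc1 | intermediate (not isolated)
18 | (3R,5S,7R,14Z)-5-hydroperoxy-3,5,7-trimethyl-15-phenylpentadec-14-en-2-one | CC(=O)[C@H](C)C[C@@](C)(OO)C[C@H](C)CCCCCC/C=C\c1ccccc1 | intermediate (not isolated)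
19 | (3S,4R,6S)-3,4,6-trimethyl-6-[(2R,9Z)-2-methyl-10-phenyldec-9-en-1-yl]-1,2-dioxan-3-ol | C[C@H](CCCCCC/C=C\c1ccccc1)C[C@@]1(C)C[C@@H](C)[C@@](C)(O)OO1 | target

## Step count and risks

Total step count: 8. Longest linear sequence: 8 steps (1 → 19); the second fragment 12 is used as purchased.

Most likely to fail, in order:

Step 8. The Co–H catalyst may also transfer hydrogen to the Z-styrene (reduction, peroxidation or Z→E isomerisation), C6 is formed without stereocontrol, and the peroxyhemiketal is labile. Fallback (sets out from 16, comes back at 19): ionic hydroperoxymercuration in place of radical chemistry. Ketone 16 is treated with Hg(OAc)2 and 50% H2O2 (THF, 0 °C, cat. HClO4). The mercurinium ion of the more nucleophilic 1,1-disubstituted alkene is opened at the tertiary carbon by the peroxide oxygen, and the ring closes on the ketone to give {[(3S,4R,6S)-3-hydroxy-3,4-dimethyl-6-[(2R,9Z)-2-methyl-10-phenyldec-9-en-1-yl]-1,2-dioxan-6-yl]methyl}mercury(II) acetate F1. Brief alkaline NaBH4 reduction (0 °C) replaces mercury by hydrogen to give 19. This avoids hydrogen-atom transfer to the styrene, but C6 is still uncontrolled and the 6-epimer must be separated.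

Step 6. Zinc insertion into the bromide may be sluggish, and the alkyl–Pd intermediate can undergo β-hydride elimination or isomerise the new 1,1-disubstituted alkene. Fallback (sets out from 11, comes back at 15): a normal-polarity enolate alkylation.
- Stille coupling of 11 with (tributylstannyl)methanol (Pd(PPh3)4, LiCl, dioxane, 90 °C) gives (4R,11Z)-4-methyl-2-methylidene-12-phenyldodec-11-en-1-ol F2.
- CBr4/PPh3 (CH2Cl2, 0 °C) gives (4R,11Z)-2-(bromomethyl)-4-methyl-12-phenyldodeca-1,11-diene F3.
- Alkylation of the sodium enolate of (4S)-4-benzyl-3-propanoyl-1,3-oxazolidin-2-one (NaHMDS, THF, −78 °C) gives (4S)-4-benzyl-3-[(2R,6R,13Z)-2,6-dimethyl-4-methylidene-14-phenyltetradec-13-enoyl]-1,3-oxazolidin-2-one F4, with the (2R) centre set by the auxiliary.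
- Me3Al/MeNH(OMe)·HCl (CH2Cl2, 0 °C) converts F4 into Weinreb amide 15, which is taken on with MeMgBr as in step 7.

Step 4. MeMgBr can add 1,2 to the methyl ketone, and the ee depends on slow addition and temperature. Fallback (sets out from 5, comes back at 9): move the stereo-defining addition to a thioester, which does not suffer 1,2-addition, and build the methyl ketone afterwards.
- DIBAL-H reduction of 5 to aldehyde 7 and in-situ Wittig reaction with S-ethyl 2-(triphenyl-λ5-phosphanylidene)ethanethioate gives S-ethyl (2E,10Z)-11-phenylundeca-2,10-dienethioate F5.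
- MeMgBr with CuBr·SMe2/JosiPhos (t-BuOMe, −75 °C) gives S-ethyl (3R,10Z)-3-methyl-11-phenylundec-10-enethioate F6.
- Me2CuLi (Et2O, −78 °C) converts the thioester into methyl ketone 9.

Further compounds

F1 | step 8 | {[(3S,4R,6S)-3-hydroxy-3,4-dimethyl-6-[(2R,9Z)-2-methyl-10-phenyldec-9-en-1-yl]-1,2-dioxan-6-yl]methyl}mercury(II) acetate | C[C@H](CCCCCC/C=C\c1ccccc1)C[C@@]1(C[Hg]OC(C)=O)C[C@@H](C)[C@@](C)(O)OO1
F2 | step 6 | (4R,11Z)-4-methyl-2-methylidene-12-phenyldodec-11-en-1-ol | OCC(=C)C[C@H](C)CCCCCC/C=C\c1ccccc1
F3 | step 6 | (4R,11Z)-2-(bromomethyl)-4-methyl-12-phenyldodeca-1,11-diene | BrCC(=C)C[C@H](C)CCCCCC/C=C\c1ccccc1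
F4 | step 6 | (4S)-4-benzyl-3-[(2R,6R,13Z)-2,6-dimethyl-4-methylidene-14-phenyltetradec-13-enoyl]-1,3-oxazolidin-2-one | O=C1OC[C@H](Cc2ccccc2)N1C(=O)[C@H](C)CC(=C)C[C@H](C)CCCCCC/C=C\c1ccccc1
F5 | step 4 | S-ethyl (2E,10Z)-11-phenylundeca-2,10-dienethioate | CCSC(=O)/C=C/CCCCCC/C=C\c1ccccc1
F6 | step 4 | S-ethyl (3R,10Z)-3-methyl-11-phenylundec-10-enethioate | CCSC(=O)C[C@H](C)CCCCCC/C=C\c1ccccc1
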